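**Plan**

- Retrosynthesis: the first cut is at the two C5''–CH2 bonds that tie each outer 2-hydroxybenzyl group to its inner phenol ring. The second is at the two boron–pinacol ester links, and the last at the C6–CH2 and C8–CH2 bonds to ring A of the flavanone.
- Enabling feature: each outer ring carries its OH ortho to the bridging CH2, so the unit is what the ortho-quinone methide of 2-hydroxybenzyl alcohol delivers. It sits on C5'', the carbon para to the inner C2''–OH, where a boron atom can be placed beforehand and turns the ipso carbon into the nucleophile.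
- Forward: aldehyde 1 is reduced to the boron-bearing salicyl alcohol 2. Two molecules of 2 are joined to C6 and C8 of (2S)-pinostrobin 3 to give bis(pinacol boronate) 4, and pinacol is removed to give bis(boronic acid) 5. Then 5 and 2-hydroxybenzyl alcohol 6 pass through the boron-bound intermediates 7 and 8 to the target 9. No ring is formed; all rings are bought.
- Stereochemistry: the only stereocentre, C2 (S), comes with natural (2S)-pinostrobin. After it enters, the flavanone meets no base, so the retro-oxa-Michael opening of ring C that would racemise C2 is avoided.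

Key step: step 4

Assumption: catalogue (2S)-pinostrobin is taken as enantiopure; because natural samples can be partly racemic, its ee would be checked by chiral HPLC and raised by recrystallisation before use.

Locants: flavanone numbering for rings A, B and C. The inner benzyl rings carry doubly primed locants (C1'' bears the CH2, C2'' the OH, C5'' is para to that OH); the outer rings carry quadruply primed locants.

**Route**

Step 1
Reactants: 1 2-hydroxy-5-(4,4,5,5-tetramethyl-1,3,2-dioxaborolan-2-yl)benzaldehyde
Product: 2 2-(hydroxymethyl)-4-(4,4,5,5-tetramethyl-1,3,2-dioxaborolan-2-yl)phenol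
Conditions: NaBH4, MeOH–THF, 0 °C; aq. NH4Cl
Reagents that add atoms: none
Why: NaBH4 reduction of an aryl aldehyde to the benzylic alcohol, which should leave the pinacol boronate and the phenol untouched and creates no stereocentre.

Step 2
Reactants: 3 (2S)-pinostrobin; 2 2-(hydroxymethyl)-4-(4,4,5,5-tetramethyl-1,3,2-dioxaborolan-2-yl)phenol (2.4 equiv)
Product: 4 (2S)-5-hydroxy-6,8-bis[2-hydroxy-5-(4,4,5,5-tetramethyl-1,3,2-dioxaborolan-2-yl)benzyl]-7-methoxyflavanone
Conditions: ZnCl2 (anhydrous, excess), 1,4-dioxane, 70 °C
Reagents that add atoms: none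
Why: Friedel–Crafts ortho-hydroxybenzylation through the zinc-bound ortho-quinone methide of 2, a reaction type established for 5,7-dioxygenated flavanones with salicyl alcohols: C6 and C8 are the only free positions of the phloroglucinol-type ring A and both are wanted, the pinacol boronate should be a bystander because its hindered ipso carbon cannot compete with C6/C8 and anhydrous ZnCl2 in dioxane is a weak proton source, and C2 should hold because no base is present and the plain phenyl ring B offers no quinone methide path for opening ring C.

Step 3
Reactants: 4 (2S)-5-hydroxy-6,8-bis[2-hydroxy-5-(4,4,5,5-tetramethyl-1,3,2-dioxaborolan-2-yl)benzyl]-7-methoxyflavanone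
Product: 5 (2S)-6,8-bis(5-borono-2-hydroxybenzyl)-5-hydroxy-7-methoxyflavanone
Conditions: MeB(OH)2 (excess), acetone–0.1 M aq. HCl, rt; evaporation, product used without chromatography
Reagents that add atoms: methylboronic acid, CB(O)O
Why: Acid-assisted boronic ester transesterification, in which pinacol passes to the excess methylboronic acid and both its pinacol ester and the surplus reagent leave on evaporation, while dilute acid at room temperature should neither protodeboronate the para-hydroxyaryl boronic acid nor disturb C2.

Step 4
Reactants: 5 (2S)-6,8-bis(5-borono-2-hydroxybenzyl)-5-hydroxy-7-methoxyflavanone; 6 2-hydroxybenzyl alcohol (2.05 equiv)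
Product: 9 5''-(2''''-hydroxybenzyl)uvarinol (target), via bis(benzodioxaborin) 7 (not isolated), via bis(aryl borate) 8 (not isolated)
Conditions: 6, 4 Å MS, THF–toluene, rt; then 3,3'-dibromo-1,1'-bi-2-naphthol (20 mol%, racemic), 60 °C; aq. NH4Cl
Reagents that add atoms: none
Why: Proposed new method: each boronic acid of 5 condenses with the phenol and benzylic hydroxyl of 6 to the six-membered cyclic boronate 7; exchange of a B–O bond for a naphtholate of the electron-poor binaphthol raises the Lewis acidity at boron, the benzylic C–O bond ionises, and the resulting ortho-quinone methide stays bound through its oxygen to a four-coordinate boron. The aryl group, a para-hydroxyphenyl that is strongly nucleophilic at its boron-bearing carbon, then shifts from boron to the methide CH2 through a six-membered array (C5''–B–O–C=C–CH2), which gives borate 8 and, on hydrolysis, 9 and boric acid. The closest known reaction type is the biphenol-catalysed 1,4-addition of aryl and alkenyl boronates to ortho-quinone methides (a Petasis-type boron-to-carbon transfer), shown for aryl-substituted methides; the unsubstituted methide and the free polyphenol are the extension, supported by the known behaviour of 2-aryl-4H-1,3,2-benzodioxaborins as ortho-quinone methide sources. No ring closes and no stereocentre forms, so a racemic catalyst suffices, and C2 should be safe because the medium holds neither base nor mineral acid. The step needs attack at C5'' and not at C3'' or on the outer phenol rings of the product; this is secured by the position of boron and the intramolecular delivery, and by using no more than one equivalent of 6 per boron so that no free methide remains for Friedel–Crafts chain growth.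

**Compound list**

1 | 2-hydroxy-5-(4,4,5,5-tetramethyl-1,3,2-dioxaborolan-2-yl)benzaldehyde | O=Cc1cc(B2OC(C)(C)C(C)(C)O2)ccc1O | starting material
2 | 2-(hydroxymethyl)-4-(4,4,5,5-tetramethyl-1,3,2-dioxaborolan-2-yl)phenol | OCc1cc(B2OC(C)(C)C(C)(C)O2)ccc1O | intermediate
3 | (2S)-pinostrobin, (2S)-5-hydroxy-7-methoxy-2-phenylchroman-4-one | COc1cc(O)c2c(c1)O[C@H](c1ccccc1)CC2=O | starting material
4 | (2S)-5-hydroxy-6,8-bis[2-hydroxy-5-(4,4,5,5-tetramethyl-1,3,2-dioxaborolan-2-yl)benzyl]-7-methoxyflavanone | COc1c(Cc2cc(B3OC(C)(C)C(C)(C)O3)ccc2O)c(O)c2c(c1Cc1cc(B3OC(C)(C)C(C)(C)O3)ccc1O)O[C@H](c1ccccc1)CC2=O | intermediate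
5 | (2S)-6,8-bis(5-borono-2-hydroxybenzyl)-5-hydroxy-7-methoxyflavanone | COc1c(Cc2cc(B(O)O)ccc2O)c(O)c2c(c1Cc1cc(B(O)O)ccc1O)O[C@H](c1ccccc1)CC2=O | intermediate
6 | 2-hydroxybenzyl alcohol | OCc1ccccc1O | starting material
7 | (2S)-6,8-bis[5-(4H-1,3,2-benzodioxaborin-2-yl)-2-hydroxybenzyl]-5-hydroxy-7-methoxyflavanone (cyclic boronate of each boron with 6) | COc1c(Cc2cc(B3OCc4ccccc4O3)ccc2O)c(O)c2c(c1Cc1cc(B3OCc4ccccc4O3)ccc1O)O[C@H](c1ccccc1)CC2=O | intermediate
8 | (2S)-6,8-bis{5-[2-(dihydroxyboryloxy)benzyl]-2-hydroxybenzyl}-5-hydroxy-7-methoxyflavanone (target with B(OH)2 on each outer phenol oxygen, drawn as the hydrated monomer; in the dry flask its anhydride or catalyst-bound ester) | COc1c(Cc2cc(Cc3ccccc3OB(O)O)ccc2O)c(O)c2c(c1Cc1cc(Cc3ccccc3OB(O)O)ccc1O)O[C@H](c1ccccc1)CC2=O | intermediate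
9 | 5''-(2''''-hydroxybenzyl)uvarinol, (2S)-5-hydroxy-6,8-bis[2-hydroxy-5-(2-hydroxybenzyl)benzyl]-7-methoxyflavanone | COc1c(Cc2cc(Cc3ccccc3O)ccc2O)c(O)c2c(c1Cc1cc(Cc3ccccc3O)ccc1O)O[C@H](c1ccccc1)CC2=O | target

**Count**

Total steps: 4. Longest linear sequence: 4 steps (1 → 2 → 4 → 5 → 9); 3 steps from (2S)-pinostrobin.

**Steps most likely to fail**

1. Step 4. Ionisation of the primary benzylic C–O bond inside boronate 7 may be too slow. Protodeboronation, or release of free methide followed by unselective Friedel–Crafts chain growth on the outer phenol rings, could then overtake the templated aryl shift. The fallback uses known chemistry without boron and sets out from 3. ZnCl2-mediated Friedel–Crafts hydroxybenzylation of 3 with 6 (2.4 equiv, dioxane, 70 °C) should give (2S)-5-hydroxy-6,8-bis(2-hydroxybenzyl)-7-methoxyflavanone F1. A second ZnCl2-mediated hydroxybenzylation of F1 with 5-bromo-2-hydroxybenzyl alcohol (OCc1cc(Br)ccc1O, 2.0 equiv) relies on the innate para preference of the inner phenols for C5'', while bromine blocks the para carbon of each incoming ring against chain growth. It should give (2S)-6,8-bis[5-(5-bromo-2-hydroxybenzyl)-2-hydroxybenzyl]-5-hydroxy-7-methoxyflavanone F2. Hydrodebromination (H2, Pd/C, NaHCO3, EtOAc–MeOH, rt, stopped once the bromide is consumed) comes back to the route at 9.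

2. Step 2. Boron may be lost during the Lewis-acid alkylation, either by protodeboronation with the water set free or by ipso attack of the methide on a boron-bearing carbon, and the second, more hindered alkylation may stall. The fallback introduces boron after the C–C bonds and sets out from 3. The same ZnCl2 coupling with 5-bromo-2-hydroxybenzyl alcohol (2.4 equiv) should give (2S)-6,8-bis(5-bromo-2-hydroxybenzyl)-5-hydroxy-7-methoxyflavanone F3. Miyaura borylation (bis(pinacolato)diboron, PdCl2(dppf), KOAc, dioxane, 80 °C) then comes back to the route at 4. The reaction time is kept short and the ee checked, because acetate at this temperature could start reversible opening of ring C.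

3. Step 3. The ester exchange may stop short of completion, or the electron-rich aryl–boron bond may be cleaved by the aqueous acid. The fallback goes through an isolable fluoroborate and sets out from 4. KHF2 in aqueous MeOH at rt should give dipotassium (2S)-5-hydroxy-7-methoxy-6,8-bis[2-hydroxy-5-(trifluoroborato)benzyl]flavanone F4, freed from pinacol by evaporation and trituration. Hydrolysis with Me3SiCl and water in MeCN at rt comes back to the route at 5.

**Further compounds**

F1 | step 4 | (2S)-5-hydroxy-6,8-bis(2-hydroxybenzyl)-7-methoxyflavanone | COc1c(Cc2ccccc2O)c(O)c2c(c1Cc1ccccc1O)O[C@H](c1ccccc1)CC2=O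
F2 | step 4 | (2S)-6,8-bis[5-(5-bromo-2-hydroxybenzyl)-2-hydroxybenzyl]-5-hydroxy-7-methoxyflavanone | COc1c(Cc2cc(Cc3cc(Br)ccc3O)ccc2O)c(O)c2c(c1Cc1cc(Cc3cc(Br)ccc3O)ccc1O)O[C@H](c1ccccc1)CC2=O
F3 | step 2 | (2S)-6,8-bis(5-bromo-2-hydroxybenzyl)-5-hydroxy-7-methoxyflavanone | COc1c(Cc2cc(Br)ccc2O)c(O)c2c(c1Cc1cc(Br)ccc1O)O[C@H](c1ccccc1)CC2=O
F4 | step 3 | dipotassium (2S)-5-hydroxy-7-methoxy-6,8-bis[2-hydroxy-5-(trifluoroborato)benzyl]flavanone | [K+].[K+].COc1c(Cc2cc([B-](F)(F)F)ccc2O)c(O)c2c(c1Cc1cc([B-](F)(F)F)ccc1O)O[C@H](c1ccccc1)CC2=O
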